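**Retrosynthetic overview**

1. The last step is a single hydrogenolysis that removes four benzyl groups (two ArO–Bn, CO2–Bn, C13'O–Bn) from the fully assembled chain; the (R)-C2' acetate is already in place.
2. Key disconnection C6'–C7' (CH2–CH2): one-pot 9-BBN hydroboration of the C5'=C6' vinyl group of the complete aryl half, then Pd-catalysed alkyl–alkyl Suzuki–Miyaura coupling with benzyl 7-bromoheptyl ether, forming the bond at its final oxidation level.
3. Enabling feature: the heteroatom-free decamethylene run C3'–C12' between the C2' carbinol and C13'–O. C6'–C7' has no stereocentre or functional group beside it, C6' is the terminal vinyl carbon supplied by the commercial (R)-epoxide, and it lies four bonds from the C2' acetate and six from the benzoate ring, so β-elimination and chelation cannot interfere.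
4. Aryl half: the aryl–C1' bond and the C2' configuration come from Cu-catalysed opening of (R)-1,2-epoxy-5-hexene by the 3,5-bis(benzyloxy)phenyl Grignard reagent (alkoxide acetylated in the flask); the carboxyl carbon comes from Vilsmeier–Haack formylation, Pinnick oxidation and benzylation.
5. Rings: none is formed or broken; the benzene ring of the resorcylic acid is bought as 5-bromoresorcinol.

Key step: step 7

Remark: side-chain carbons are numbered C1' (benzylic CH2) to C13' (CH2OH); 5-bromoresorcinol, (R)-1,2-epoxy-5-hexene and 7-bromoheptan-1-ol are taken as commercial.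

**Route**

Step 1
Reactants: 1 5-bromobenzene-1,3-diol
Product: 2 1,3-bis(benzyloxy)-5-bromobenzene
Conditions: BnBr (2.2 equiv), K2CO3, DMF, rt → 60 °C
Reagents that add atoms: benzyl bromide BrCc1ccccc1
Why: Williamson ether synthesis on both phenols (carbonate-mediated SN2 on benzyl bromide) installs protecting groups that tolerate the Grignard, Vilsmeier and borane steps and are removed together at the end.

Step 2
Reactants: 2 1,3-bis(benzyloxy)-5-bromobenzene; 3 (2R)-2-(but-3-en-1-yl)oxirane [(R)-1,2-epoxy-5-hexene]
Product: 6 (2R)-1-[3,5-bis(benzyloxy)phenyl]hex-5-en-2-yl acetate, via aryl Grignard reagent 4 (not isolated), via bromomagnesium alkoxide 5 (not isolated)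
Conditions: Mg, THF, reflux; CuI (10 mol%), 3 (1.1 equiv), −30 → 0 °C; then Ac2O (DMAP cat.), 0 °C → rt
Reagents that add atoms: acetic anhydride CC(=O)OC(C)=O
Why: Grignard formation followed by copper-catalysed SN2 opening of the monosubstituted epoxide at its unsubstituted carbon forms the aryl–C1' bond without touching the stereocentre, so C2' takes its (R) configuration directly from 3, and the magnesium alkoxide is O-acylated by acetic anhydride in the same flask (epoxide opening by an aryl Grignard/cuprate, then alkoxide acetylation).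

Step 3
Reactants: 6 (2R)-1-[3,5-bis(benzyloxy)phenyl]hex-5-en-2-yl acetate
Product: 8 (2R)-1-[3,5-bis(benzyloxy)-2-formylphenyl]hex-5-en-2-yl acetate, via aryl iminium salt 7 (not isolated)
Conditions: POCl3 (1.5 equiv), DMF, 0 °C → rt; then H2O, 0 °C → rt
Reagents that add atoms: N,N-dimethylformamide CN(C)C=O; water O
Why: Vilsmeier–Haack formylation: the chloroiminium ion should attack the ring carbon ortho to the alkyl group and para to a benzyloxy group (two equivalent sites) in preference to the more crowded carbon between the two benzyloxy groups, as is usual for 5-alkylresorcinol diethers, while the acetate and the vinyl group are inert to the reagent.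

Step 4
Reactants: 8 (2R)-1-[3,5-bis(benzyloxy)-2-formylphenyl]hex-5-en-2-yl acetate
Product: 9 2-[(2R)-2-(acetyloxy)hex-5-en-1-yl]-4,6-bis(benzyloxy)benzoic acid
Conditions: NaClO2, NaH2PO4, 2-methyl-2-butene (excess), t-BuOH/THF/H2O, 0 °C → rt
Reagents that add atoms: sodium chlorite [Na+].[O-]Cl=O
Why: Pinnick oxidation: chlorous acid converts the hindered aryl aldehyde into the acid under buffered conditions that spare the acetate, and the excess 2-methyl-2-butene intercepts hypochlorous acid before it can chlorinate the electron-rich ring or the vinyl group.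

Step 5
Reactants: 9 2-[(2R)-2-(acetyloxy)hex-5-en-1-yl]-4,6-bis(benzyloxy)benzoic acid
Product: 10 benzyl 2-[(2R)-2-(acetyloxy)hex-5-en-1-yl]-4,6-bis(benzyloxy)benzoate
Conditions: BnBr, KHCO3, DMF, rt
Reagents that add atoms: benzyl bromide BrCc1ccccc1
Why: SN2 O-alkylation of the carboxylate with benzyl bromide under bicarbonate, too mild to cleave the acetate, masks the acid (which would consume 9-BBN in step 7) as an ester that falls in the final hydrogenolysis.

Step 6
Reactants: 11 7-bromoheptan-1-ol
Product: 12 {[(7-bromoheptyl)oxy]methyl}benzene (benzyl 7-bromoheptyl ether)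
Conditions: benzyl 2,2,2-trichloroacetimidate (1.3 equiv), TfOH (5 mol%), CH2Cl2/cyclohexane, 0 °C → rt
Reagents that add atoms: benzyl 2,2,2-trichloroacetimidate N=C(OCc1ccccc1)C(Cl)(Cl)Cl
Why: Acid-catalysed O-benzylation with the trichloroacetimidate (SN1-type benzyl transfer) avoids the alkoxide conditions under which the bromo alcohol would alkylate itself.

Step 7
Reactants: 10 benzyl 2-[(2R)-2-(acetyloxy)hex-5-en-1-yl]-4,6-bis(benzyloxy)benzoate; 12 {[(7-bromoheptyl)oxy]methyl}benzene
Product: 14 benzyl 2-[(2R)-2-(acetyloxy)-13-(benzyloxy)tridecyl]-4,6-bis(benzyloxy)benzoate, via B-alkyl-9-BBN adduct 13 (not isolated)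
Conditions: 9-BBN (1.15 equiv), THF, 0 °C → rt; then 12 (1.2 equiv), Pd(OAc)2 (4 mol%), PCy3 (8 mol%), K3PO4·H2O (1.3 equiv), THF, rt
Reagents that add atoms: none
Why: 9-BBN should add to the monosubstituted C5'=C6' alkene with anti-Markovnikov selectivity, placing boron on C6' much faster than it reduces the acetate or the hindered benzyl ester; Pd(0)/PCy3 then inserts into the primary C7'–Br bond of 12 by SN2-type oxidative addition, the hydroxide-bound borate transfers its primary alkyl group (the two secondary bicyclooctyl B–C bonds do not migrate) and reductive elimination forms the C6'–C7' single bond. The closest known reaction type is the room-temperature alkyl–alkyl Suzuki–Miyaura coupling of primary alkyl bromides bearing β-hydrogens with B-alkyl-9-BBN reagents under Pd(OAc)2/PCy3/K3PO4·H2O. No ring is closed and no stereocentre is formed; C2' lies four bonds from boron and is not touched. The step needs chemoselective hydroboration (secured by the single unhindered terminal alkene and the low reactivity of 9-BBN toward esters at room temperature), transmetalation faster than β-hydride elimination from the alkylpalladium intermediate (secured by the bulky electron-rich PCy3 and two unbranched primary partners) and survival of the acetate (hydrated K3PO4 in THF at room temperature should be too weak to cleave it). In one operation the vinyl terminus becomes the complete, saturated C1'–C13' chain with every oxygen substituent of the target in place, so that only hydrogenolysis remains.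

Step 8
Reactants: 14 benzyl 2-[(2R)-2-(acetyloxy)-13-(benzyloxy)tridecyl]-4,6-bis(benzyloxy)benzoate
Product: 15 2-[(2R)-2-(acetyloxy)-13-hydroxytridecyl]-4,6-dihydroxybenzoic acid
Conditions: H2 (1 atm), 10% Pd/C, EtOAc/EtOH, rt
Reagents that add atoms: none
Why: Heterogeneous palladium hydrogenolysis cleaves the four benzylic C–O bonds (two aryl benzyl ethers, the benzyl ester and the primary alkyl benzyl ether) under neutral conditions, whereas the C2' acetate is an unactivated secondary alkyl ester on a non-benzylic carbon, so acetate and configuration should survive.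

**Compound list**

1 | 5-bromobenzene-1,3-diol (5-bromoresorcinol) | Oc1cc(O)cc(Br)c1 | starting material
2 | 1,3-bis(benzyloxy)-5-bromobenzene | Brc1cc(OCc2ccccc2)cc(OCc2ccccc2)c1 | intermediate
3 | (2R)-2-(but-3-en-1-yl)oxirane [(R)-1,2-epoxy-5-hexene] | C=CCC[C@@H]1CO1 | starting material
4 | [3,5-bis(benzyloxy)phenyl]magnesium bromide | Br[Mg]c1cc(OCc2ccccc2)cc(OCc2ccccc2)c1 | intermediate
5 | bromomagnesium (2R)-1-[3,5-bis(benzyloxy)phenyl]hex-5-en-2-olate | Br[Mg]O[C@H](CCC=C)Cc1cc(OCc2ccccc2)cc(OCc2ccccc2)c1 | intermediate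
6 | (2R)-1-[3,5-bis(benzyloxy)phenyl]hex-5-en-2-yl acetate | CC(=O)O[C@H](CCC=C)Cc1cc(OCc2ccccc2)cc(OCc2ccccc2)c1 | intermediate
7 | N-({2-[(2R)-2-(acetyloxy)hex-5-en-1-yl]-4,6-bis(benzyloxy)phenyl}methylidene)-N-methylmethanaminium dichlorophosphate | CC(=O)O[C@H](CCC=C)Cc1cc(OCc2ccccc2)cc(OCc2ccccc2)c1C=[N+](C)C.[O-]P(=O)(Cl)Cl | intermediate
8 | (2R)-1-[3,5-bis(benzyloxy)-2-formylphenyl]hex-5-en-2-yl acetate | CC(=O)O[C@H](CCC=C)Cc1cc(OCc2ccccc2)cc(OCc2ccccc2)c1C=O | intermediate
9 | 2-[(2R)-2-(acetyloxy)hex-5-en-1-yl]-4,6-bis(benzyloxy)benzoic acid | CC(=O)O[C@H](CCC=C)Cc1cc(OCc2ccccc2)cc(OCc2ccccc2)c1C(=O)O | intermediate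
10 | benzyl 2-[(2R)-2-(acetyloxy)hex-5-en-1-yl]-4,6-bis(benzyloxy)benzoate | CC(=O)O[C@H](CCC=C)Cc1cc(OCc2ccccc2)cc(OCc2ccccc2)c1C(=O)OCc3ccccc3 | intermediate
11 | 7-bromoheptan-1-ol | OCCCCCCCBr | starting material
12 | {[(7-bromoheptyl)oxy]methyl}benzene | BrCCCCCCCOCc1ccccc1 | intermediate
13 | benzyl 2-[(2R)-2-(acetyloxy)-6-(9-borabicyclo[3.3.1]nonan-9-yl)hexyl]-4,6-bis(benzyloxy)benzoate | CC(=O)O[C@H](CCCCB4C5CCCC4CCC5)Cc1cc(OCc2ccccc2)cc(OCc2ccccc2)c1C(=O)OCc3ccccc3 | intermediate
14 | benzyl 2-[(2R)-2-(acetyloxy)-13-(benzyloxy)tridecyl]-4,6-bis(benzyloxy)benzoate | CC(=O)O[C@H](CCCCCCCCCCCOCc4ccccc4)Cc1cc(OCc2ccccc2)cc(OCc2ccccc2)c1C(=O)OCc3ccccc3 | intermediate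
15 | 2-[(2R)-2-(acetyloxy)-13-hydroxytridecyl]-4,6-dihydroxybenzoic acid | CC(=O)O[C@H](CCCCCCCCCCCO)Cc1cc(O)cc(O)c1C(=O)O | target

**Totals**

Total step count: 8. Longest linear sequence: 7 steps (steps 1, 2, 3, 4, 5, 7, 8 from 5-bromoresorcinol); step 6 is a one-step side branch.

**Steps most likely to fail**

Step 7. What may go wrong: β-hydride elimination from the C7' alkylpalladium(II) intermediate before transmetalation, slow alkyl transfer from the hindered borate, or partial reduction of ester groups by residual B–H. The fallback forms the same bond as an alkene by Wittig olefination; it sets out from 10 and 12 and comes back to the route at 15.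
- 10 is hydroborated as in step 7 (to 13) and oxidised with NaBO3·4H2O in THF/H2O to the primary alcohol benzyl 2-[(2R)-2-(acetyloxy)-6-hydroxyhexyl]-4,6-bis(benzyloxy)benzoate F1.
- Dess–Martin periodinane (NaHCO3, CH2Cl2) should convert it into the aldehyde benzyl 2-[(2R)-2-(acetyloxy)-6-oxohexyl]-4,6-bis(benzyloxy)benzoate F2.
- 12 is heated with PPh3 in MeCN to give [7-(benzyloxy)heptyl]triphenylphosphonium bromide F3.
- The ylide from F3 (NaHMDS, THF, −78 °C) should react with the aldehyde faster than with either ester to give benzyl 2-[(2R,6Z)-2-(acetyloxy)-13-(benzyloxy)tridec-6-en-1-yl]-4,6-bis(benzyloxy)benzoate F4.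
- Under the conditions of step 8 the C6'=C7' alkene is saturated while the four benzyl groups are cleaved, giving 15.

Step 3. What may go wrong: attack of the bulky chloroiminium ion at the ring carbon between the two benzyloxy groups, sluggish reaction next to the branched side chain, or acid-promoted loss of a benzyl ether. The fallback delivers the carboxyl carbon by palladium catalysis instead of electrophilic formylation; it sets out from 6 and comes back at 10, replacing steps 3–5.
- NBS in MeCN at 0 °C (a small electrophile that in 5-alkylresorcinol diethers selects the carbon para to an alkoxy group and ortho to the alkyl group) should give (2R)-1-[3,5-bis(benzyloxy)-2-bromophenyl]hex-5-en-2-yl acetate F5.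
- Pd-catalysed benzyloxycarbonylation (Pd(OAc)2, Xantphos, CO 1 atm, BnOH, Et3N, toluene, 80 °C) should then give 10 directly.

Step 8. What may go wrong: slow hydrogenolysis of the unactivated primary alkyl benzyl ether, so that the free resorcylic acid is exposed to the catalyst for a long time and may decarboxylate or undergo acyl transfer. The fallback changes the protecting group on the C13' oxygen to a silyl ether removed separately by mild acid; it sets out from 11 and 13 and comes back at 15.
- 11 is silylated (TBSCl, imidazole, DMF) to [(7-bromoheptyl)oxy](tert-butyl)dimethylsilane F6.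
- F6 is coupled with 13 under the conditions of step 7 to give benzyl 2-[(2R)-2-(acetyloxy)-13-{[tert-butyl(dimethyl)silyl]oxy}tridecyl]-4,6-bis(benzyloxy)benzoate F7.
- Brief hydrogenolysis (H2, Pd/C, EtOAc), which only has to cleave the fast-reacting aryl benzyl ethers and the benzyl ester, should give 2-[(2R)-2-(acetyloxy)-13-{[tert-butyl(dimethyl)silyl]oxy}tridecyl]-4,6-dihydroxybenzoic acid F8.
- AcOH/THF/H2O at rt removes the primary silyl ether without touching the acetate and gives 15.

Further compounds
F1 | step 7 | benzyl 2-[(2R)-2-(acetyloxy)-6-hydroxyhexyl]-4,6-bis(benzyloxy)benzoate | CC(=O)O[C@H](CCCCO)Cc1cc(OCc2ccccc2)cc(OCc2ccccc2)c1C(=O)OCc3ccccc3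
F2 | step 7 | benzyl 2-[(2R)-2-(acetyloxy)-6-oxohexyl]-4,6-bis(benzyloxy)benzoate | CC(=O)O[C@H](CCCC=O)Cc1cc(OCc2ccccc2)cc(OCc2ccccc2)c1C(=O)OCc3ccccc3
F3 | step 7 | [7-(benzyloxy)heptyl]triphenylphosphonium bromide | [Br-].c1ccccc1[P+](CCCCCCCOCc1ccccc1)(c1ccccc1)c1ccccc1
F4 | step 7 | benzyl 2-[(2R,6Z)-2-(acetyloxy)-13-(benzyloxy)tridec-6-en-1-yl]-4,6-bis(benzyloxy)benzoate | CC(=O)O[C@H](CCC/C=C\CCCCCCOCc4ccccc4)Cc1cc(OCc2ccccc2)cc(OCc2ccccc2)c1C(=O)OCc3ccccc3
F5 | step 3 | (2R)-1-[3,5-bis(benzyloxy)-2-bromophenyl]hex-5-en-2-yl acetate | CC(=O)O[C@H](CCC=C)Cc1cc(OCc2ccccc2)cc(OCc2ccccc2)c1Br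
F6 | step 8 | [(7-bromoheptyl)oxy](tert-butyl)dimethylsilane | CC(C)(C)[Si](C)(C)OCCCCCCCBr
F7 | step 8 | benzyl 2-[(2R)-2-(acetyloxy)-13-{[tert-butyl(dimethyl)silyl]oxy}tridecyl]-4,6-bis(benzyloxy)benzoate | CC(=O)O[C@H](CCCCCCCCCCCO[Si](C)(C)C(C)(C)C)Cc1cc(OCc2ccccc2)cc(OCc2ccccc2)c1C(=O)OCc3ccccc3
F8 | step 8 | 2-[(2R)-2-(acetyloxy)-13-{[tert-butyl(dimethyl)silyl]oxy}tridecyl]-4,6-dihydroxybenzoic acid | CC(=O)O[C@H](CCCCCCCCCCCO[Si](C)(C)C(C)(C)C)Cc1cc(O)cc(O)c1C(=O)O
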